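## The problem

1. The target 27 is a flavan: ring A is fused to a dihydropyran ring C, which carries ring B at C2, an isopropyl group at C3 and an isobutyl group at C4.
2. Ring A is a 5,7-dihydroxy-6-carbaldehyde with C8 unsubstituted and ring B is a 2,4,6-trihydroxy-3,5-dicarbaldehyde, so three formyl groups must sit at defined positions on two rings of nearly equal nucleophilicity.
3. Ring A must be tied to the pyran oxygen through the hydroxyl para to its formyl group (O1), not through the one ortho to it (O5), although both flank C4a.
4. The three contiguous stereocentres are (2R,3R,4S): ring B and isopropyl trans, isopropyl and isobutyl cis.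
5. C2 is a doubly activated benzylic ether carbon that can ionise and re-close, so it will follow C3 under thermodynamic control; C4 cannot be corrected once set, and C3 has no handle for adjustment, so C3 must be made in the absolute sense and then direct the other two.
6. The fragile elements are the O1–C2 bond (ionisation, epimerisation, elimination into C2–C3, re-closure onto O5 once that oxygen is free), the electron-rich rings (oxidation, over-formylation at C8) and the aryl aldehydes (enolates, hydrides, organometallics).
7. The same lability is the opportunity: because C2 is benzylic to a ring with three oxygen donors, a carboxyl group on C2 can first serve to build C2–C3 by ester-enolate chemistry and then be expelled by two-electron oxidation, leaving a stabilised cation exactly where O1 needs an electrophile.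

## Retrosynthesis

**27 ⇒ 26 ⇒ 24.** The two O–CH3 bonds of ring A and the two C–CHO bonds of ring B are handled last. Ring B must stay electron-rich up to the key step, so its formyl groups come after it. They must be introduced while ring B is a free triol and ring A still carries methyl ethers, otherwise C8 would compete. Hence 27 comes from the dimethyl ether 26 by ether cleavage, and 26 from triol 24 by twofold electrophilic formylation. The forward steps must formylate ring B twice before ring A once, and cleave the ethers faster than O1–C2 ionises.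

**24 ⇒ 23.** The C4–H and C1′–H bonds and the three ring B O–H bonds go back to an exocyclic (Z)-alkene and three benzyl ethers, all answered by one hydrogenation. Compared with carrying a saturated C4 centre through the ring closure, this leaves only C3 to be made in an open chain. C4 is then set inside the ring, where C3 and the peri 5-methoxy group define the faces. The forward step must add hydrogen anti to the isopropyl group without moving the double bond into the ring.

**23 ⇒ 21 (key cut).** O1–C2 is cut. Of the pyran bonds it is the one whose formation the structure itself can drive, since C2 is benzylic to the trialkoxy ring B. A carboxyl group on C2 gives acid 21, and anodic two-electron decarboxylation should hand a C2 cation to O1. Unlike an SN2 or Mitsunobu closure of a C2 alcohol, this needs no defined C2 precursor. Unlike a cycloaddition or conjugate-addition route to ring C, it lets C3 be fixed beforehand. O5 and O7 stay methyl ethers so that closure is regiodefined, and the ring A formyl group is free so that ring A is the harder ring to oxidise.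

**21 ⇒ 20 ⇒ 17.** The carboxyl group marks C2–C3 as the bond for an ester-enolate Claisen rearrangement: acid 20 (phenol and aldehyde masked, 20 → 21 by mild acid) comes from the allylic arylacetate 17. This turns a lone carbon stereocentre between two branched groups into a secondary allylic carbinol. It also leaves the C4=C1′ alkene where the isobutyl group is needed. Only chirality transfer to C3 is asked of the rearrangement; C2 may form as either epimer.

**17 ⇒ 11 + 16.** The ester C–O bond is cut to allylic alcohol 11 and ring B arylacetic acid 16. This is the convergent junction, and the two halves share no sensitive functionality.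

**11 ⇒ 10 ⇒ 6 + 7.** The carbinol centre comes from enone 10 by catalytic asymmetric carbonyl reduction. The trisubstituted alkene comes from an aldol condensation of benzylic ketone 6 with isobutyraldehyde 7. C3 and its isopropyl group thus derive from 7, which places the two alkyl groups without ambiguity. The (E) geometry of 10 matters because it decides, together with the carbinol, the configuration of C3.

**6 ⇒ 4 + 5; 4 ⇒ 3 ⇒ 2 ⇒ 1.** The C4a–C4 bond is cut by ketone α-arylation of 3-methylbutan-2-one 5 with bromide 4; 5 supplies C4 and the isobutyl group. Bromide 4 comes from commercial aldehyde 1 by bromination ortho to the only free hydroxyl (to 2), protection of that hydroxyl (to 3) and acetalisation. Compound 1 already has O5 and O7 methylated and the future O1 free.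

**16 ⇒ 15 ⇒ 13 ⇒ 12.** The arylacetic acid is taken back through nitrile 15 to aldehyde 13 by a one-carbon homologation, and 13 to commercial 2,4,6-trihydroxybenzaldehyde 12 by benzylation. Benzyl is chosen because it leaves in the hydrogenation and frees ring B alone for formylation.

## Roads not taken

Alternative 1: The cut is at C3–CH(CH3)2 and C4–C4a, formed together by a conjunctive cross-coupling. Isopropyllithium A2 adds to boron of the (Z)-alkenyl pinacol boronate A1. A palladium catalyst with a chiral ferrocenyl bisphosphine and bromide 4 then triggers the shift of isopropyl from boron to C3 while ring A is delivered to C4, giving the secondary boronic ester A3. No ring closes.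
- Merits: C3 and C4 are set in one catalytic step, relative configuration from the alkene geometry and absolute from the ligand, and the C–B bond is a handle for stereospecific homologation.
- Weak points: a β-substituted alkenyl boronate, a secondary migrating group and a di-ortho-alkoxy aryl bromide each sit at the edge of what this coupling tolerates. Afterwards C2, ring B and O1–C2 still have to be added at a very hindered secondary boronate, in several further steps.
- Comparison: in the way C4 is fixed this road is better, because it is catalyst-controlled and does not depend on the face selectivity of a late hydrogenation. The chosen plan sets against it that C2–C3, then O1–C2 with the ring and the C2 centre, arise from two operations on one carboxyl group, and that its C–C bond formations are classical.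

Alternative 2: The cut is at O1–C2 and C4–C4a in one acid-catalysed condensation of bromophenol A5 with the 2-isopropyl-1,3-diketone A4 (accessible by C-aroylation of a symmetrical ketone). The free ortho carbon attacks the aliphatic carbonyl, the phenol oxygen condenses with the aryl ketone, and dehydration gives the flavylium salt A6.
- Merits: the whole skeleton and the heterocycle appear in one step from trivial partners. In step count and convergence this road is clearly better.
- Weak points: A6 is flat, so all three stereocentres must be created afterwards. Hydrogenation would give the all-cis array and need a C2 epimerisation, and no reliable asymmetric reduction exists for a fully substituted, hindered benzopyrylium. Ring A arrives without its formyl group and with a blocking bromine, and ring B as a trimethyl ether, so five methyl ethers must be cleaved and the rings differentiated for formylation at the end.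
- Comparison: the chosen plan is longer, but it secures the absolute configuration at C3 from a carbinol, carries the ring A formyl group from the start, and distinguishes the rings by benzyl against methyl ethers.

Alternative 3: The cut is at C4a–C4, C3–C2 and C2–O1 in a palladium-catalysed carbonylative annulation. Iodophenol A7 adds across alkyne A8, carbon monoxide A9 inserts, and the phenol takes the acyl group, closing coumarin A10.
- Merits: ring A with its formyl group, both alkyl groups and the pyranone ring come together in one step, with C2 at the carboxyl level ready for ring B. For building rings A and C this is more convergent than the chosen plan.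
- Weak points: the alkyne ends differ only in where they branch, so the 3-isopropyl-4-isobutyl and the reversed coumarin would both form. Adding a ring B organometallic to the lactone requires the free aldehyde to be protected after all. The tetrasubstituted C3=C4 bond and C2 must then be reduced with control of three stereocentres, the same unsolved problem as in alternative 2.
- Comparison: the chosen plan places isopropyl and isobutyl unambiguously, because they come from 7 and 5, and it sets C3 before the ring exists.

Key step: step 13

Assumption: in step 6 the 1-arylalkenyl group of 10 is taken to act as the large substituent and isopropyl as the small one, so that the (R)-oxazaborolidine gives the (3S) alcohol; compounds 1, 5, 7 and 12 are taken as commercial.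

## Route

Step 1
Reactants: 1 4-hydroxy-2,6-dimethoxybenzaldehyde
Product: 2 3-bromo-4-hydroxy-2,6-dimethoxybenzaldehyde
Conditions: NBS (1.0 equiv), MeCN, 0 °C
Reagents that add atoms: N-bromosuccinimide, O=C1CCC(=O)N1Br
Why: Electrophilic aromatic bromination ortho to the free hydroxyl; the two open positions of 1 are equivalent, so a single monobromide forms, and one equivalent of NBS at 0 °C holds back the dibromide.

Step 2
Reactants: 2 3-bromo-4-hydroxy-2,6-dimethoxybenzaldehyde
Product: 3 3-bromo-2,6-dimethoxy-4-(methoxymethoxy)benzaldehyde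
Conditions: MOMCl, i-Pr2NEt, CH2Cl2, 0 °C → rt
Reagents that add atoms: chloromethyl methyl ether, COCCl
Why: O-alkylation of the acidic phenol as its methoxymethyl ether, which is inert to the bases, the borane and the palladium catalyst of the next steps and small enough not to shield the neighbouring C–Br bond.

Step 3
Reactants: 3 3-bromo-2,6-dimethoxy-4-(methoxymethoxy)benzaldehyde
Product: 4 2-[3-bromo-2,6-dimethoxy-4-(methoxymethoxy)phenyl]-1,3-dioxolane
Conditions: Me3SiOCH2CH2OSiMe3, Me3SiOTf (cat.), CH2Cl2, −78 → −20 °C; pyridine
Reagents that add atoms: 1,2-bis(trimethylsilyloxy)ethane, C[Si](C)(C)OCCO[Si](C)(C)C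
Why: Aprotic silyl-transfer acetalisation (Noyori acetalisation), driven by formation of the disiloxane; without a Brønsted acid the methoxymethyl ether stays on, and the dioxolane masks the aldehyde against enolates and hydride.

Step 4
Reactants: 4 2-[3-bromo-2,6-dimethoxy-4-(methoxymethoxy)phenyl]-1,3-dioxolane; 5 3-methylbutan-2-one
Product: 6 1-[3-(1,3-dioxolan-2-yl)-2,4-dimethoxy-6-(methoxymethoxy)phenyl]-3-methylbutan-2-one
Conditions: Pd2(dba)3 (cat.), XPhos, NaOtBu, toluene, 70 °C
Reagents that add atoms: none
Why: Palladium-catalysed ketone α-arylation: the C–Br bond adds to zerovalent palladium, the sodium enolate of 5 displaces bromide and reductive elimination forms the aryl–CH2 bond (later C4a–C4). The methyl side reacts because its enolate is less hindered than the methine one, the bulky biarylphosphine is the ligand class that tolerates two ortho alkoxy groups, and the product sits as its enolate, which blocks a second arylation.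

Step 5
Reactants: 6 1-[3-(1,3-dioxolan-2-yl)-2,4-dimethoxy-6-(methoxymethoxy)phenyl]-3-methylbutan-2-one; 7 2-methylpropanal (isobutyraldehyde)
Product: 10 (4E)-4-[3-(1,3-dioxolan-2-yl)-2,4-dimethoxy-6-(methoxymethoxy)phenyl]-2,6-dimethylhept-4-en-3-one, via lithium aldolate 8 (not isolated), via β-mesyloxy ketone 9 (not isolated)
Conditions: LiN(iPr)2, THF, −78 °C; 7; MsCl, −78 → 0 °C; DBU, 0 °C → rt
Reagents that add atoms: none
Why: Directed aldol addition of the benzylic lithium enolate of 6 (the CH2 between aryl and carbonyl is the acidic site) to 7, then E1cB elimination of the mesylate formed in the flask. The (E) isomer, with the carbonyl group trans to isopropyl and the twisted aryl ring cis to it, should be the thermodynamically favoured one under DBU; any (Z) isomer has to be removed here because the alkene geometry decides the configuration of C3 in step 11.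

Step 6
Reactants: 10 (4E)-4-[3-(1,3-dioxolan-2-yl)-2,4-dimethoxy-6-(methoxymethoxy)phenyl]-2,6-dimethylhept-4-en-3-one
Product: 11 (3S,4E)-4-[3-(1,3-dioxolan-2-yl)-2,4-dimethoxy-6-(methoxymethoxy)phenyl]-2,6-dimethylhept-4-en-3-ol
Conditions: (R)-2-methyl-CBS-oxazaborolidine (20 mol%), catecholborane, toluene, −78 °C; MeOH, aq. NaOH
Reagents that add atoms: none
Why: Corey–Bakshi–Shibata reduction: the oxazaborolidine binds the carbonyl oxygen anti to the large 1-arylalkenyl group and delivers hydride to one face, setting the carbinol centre as (S). Catecholborane at low temperature avoids hydroboration and 1,4-reduction.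

Step 7
Reactants: 12 2,4,6-trihydroxybenzaldehyde
Product: 13 2,4,6-tris(benzyloxy)benzaldehyde
Conditions: BnBr, K2CO3, DMF, 60 °C
Reagents that add atoms: benzyl bromide, BrCc1ccccc1
Why: Threefold Williamson etherification; carbonate in warm DMF should also alkylate the two hydroxyls that are hydrogen-bonded to the formyl group.

Step 8
Reactants: 13 2,4,6-tris(benzyloxy)benzaldehyde
Product: 15 2-[2,4,6-tris(benzyloxy)phenyl]acetonitrile, via tosylvinylformamide salt 14 (not isolated)
Conditions: TosMIC, KOtBu, DME, −40 °C; then MeOH, 65 °C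
Reagents that add atoms: p-toluenesulfonylmethyl isocyanide, [C-]#[N+]CS(=O)(=O)c1ccc(C)cc1
Why: van Leusen reductive cyanation of an aldehyde: the TosMIC anion adds to the carbonyl group and the adduct opens to the N-formyl enamide salt 14; methanolysis removes the formyl group and sulfinate is expelled, leaving the nitrile with one more carbon.

Step 9
Reactants: 15 2-[2,4,6-tris(benzyloxy)phenyl]acetonitrile
Product: 16 2-[2,4,6-tris(benzyloxy)phenyl]acetic acid
Conditions: KOH, HOCH2CH2OH/H2O, 130 °C; then aq. HCl
Reagents that add atoms: potassium hydroxide, [K+].[OH-]; water, O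
Why: Alkaline hydrolysis of a nitrile to the carboxylate; benzyl aryl ethers are stable to hot hydroxide.

Step 10
Reactants: 11 (3S,4E)-4-[3-(1,3-dioxolan-2-yl)-2,4-dimethoxy-6-(methoxymethoxy)phenyl]-2,6-dimethylhept-4-en-3-ol; 16 2-[2,4,6-tris(benzyloxy)phenyl]acetic acid
Product: 17 (3S,4E)-4-[3-(1,3-dioxolan-2-yl)-2,4-dimethoxy-6-(methoxymethoxy)phenyl]-2,6-dimethylhept-4-en-3-yl 2-[2,4,6-tris(benzyloxy)phenyl]acetate
Conditions: DCC, DMAP (cat.), CH2Cl2, 0 °C → rt
Reagents that add atoms: none
Why: Steglich esterification (carbodiimide activation, acyl transfer through the acylpyridinium); no stereocentre is touched and the neutral conditions preserve acetal and methoxymethyl ether.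

Step 11
Reactants: 17 (3S,4E)-4-[3-(1,3-dioxolan-2-yl)-2,4-dimethoxy-6-(methoxymethoxy)phenyl]-2,6-dimethylhept-4-en-3-yl 2-[2,4,6-tris(benzyloxy)phenyl]acetate
Product: 20 (3S,4Z)-4-[3-(1,3-dioxolan-2-yl)-2,4-dimethoxy-6-(methoxymethoxy)phenyl]-6-methyl-3-(propan-2-yl)-2-[2,4,6-tris(benzyloxy)phenyl]hept-4-enoic acid (either C2 epimer), via silyl ketene acetal 18 (not isolated), via trimethylsilyl ester 19 (not isolated)
Conditions: LiN(SiMe3)2, Me3SiCl, THF, −78 °C → rt, then 45 °C; pH 5 buffer
Reagents that add atoms: none
Why: Ireland–Claisen rearrangement: O-silylation of the ester enolate gives ketene acetal 18, which rearranges through a chair with the carbinol isopropyl group equatorial, forming C2–C3 on the alkene face syn to the departing C–O bond. This carries the (S) carbinol of the (E)-alkene into (3S) at C3 and gives the (Z)-trisubstituted alkene; the C2 configuration is left open because step 13 removes it.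

Step 12
Reactants: 20 (3S,4Z)-4-[3-(1,3-dioxolan-2-yl)-2,4-dimethoxy-6-(methoxymethoxy)phenyl]-6-methyl-3-(propan-2-yl)-2-[2,4,6-tris(benzyloxy)phenyl]hept-4-enoic acid
Product: 21 (3S,4Z)-4-(3-formyl-6-hydroxy-2,4-dimethoxyphenyl)-6-methyl-3-(propan-2-yl)-2-[2,4,6-tris(benzyloxy)phenyl]hept-4-enoic acid (either C2 epimer)
Conditions: PPTS, t-BuOH/H2O (10:1), 70 °C
Reagents that add atoms: water, O
Why: Mild Brønsted-acid hydrolysis of the dioxolane and of the aryl methoxymethyl ether; the acid is too weak to protonate the twisted trisubstituted alkene (which would invite γ-lactonisation) or to let the released formaldehyde attack ring B.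

Step 13
Reactants: 21 (3S,4Z)-4-(3-formyl-6-hydroxy-2,4-dimethoxyphenyl)-6-methyl-3-(propan-2-yl)-2-[2,4,6-tris(benzyloxy)phenyl]hept-4-enoic acid
Product: 23 (2R,3R,4Z)-2-[2,4,6-tris(benzyloxy)phenyl]-5,7-dimethoxy-4-(2-methylpropylidene)-3-(propan-2-yl)-3,4-dihydro-2H-chromene-6-carbaldehyde, via benzylic cation 22 (not isolated)
Conditions: graphite anode, Pt cathode, undivided cell, constant current (about 2.2 F/mol), 2,4,6-collidine (0.5 equiv), n-Bu4NPF6, CH2Cl2, 3 Å MS, rt
Reagents that add atoms: none
Why: Proposed new method: the closest known reaction type is the Hofer–Moest (non-Kolbe) anodic decarboxylation of electron-rich arylacetic acids with capture of the cation by alcohols, water or carboxylates; capture by an internal phenol to close a flavan ring has not been shown, and the reasoning is as follows. The collidinium carboxylate of 21 gives up one electron at graphite (the carboxylate next to the trialkoxy ring B is the most easily oxidised site, ring A being deactivated by its formyl group and kept un-ionised by the substoichiometric base), CO2 is lost, and the benzylic radical is oxidised again to cation 22, whose charge is shared by three alkoxy oxygens. The ring A hydroxyl, placed to form a six-membered ring, adds to this cation (6-exo-trig with respect to the quinoid C2=C(aryl) bond), forming O1–C2 and the pyran ring, and the proton released is reduced to hydrogen at platinum, so no chemical oxidant is needed. C2 is set by the resident C3 centre: closure through a chair-like transition state places ring B and isopropyl both equatorial (2,3-trans), and because O1–C2 of 23 can re-ionise the same trans isomer is also the thermodynamic one, so the C2 configuration of 21 is erased and does not matter. The step needs oxidation of the arylacetate before the phenol, the product and the alkene; this is secured by the potential gap, by limiting the charge, and by the two ortho benzyloxy groups, which hold the new C2–H bond near the plane of ring B and so slow its loss from a product radical cation. The nucleophile is regiodefined because O5 and O7 are methyl ethers and dichloromethane offers no competing nucleophile.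

Step 14
Reactants: 23 (2R,3R,4Z)-2-[2,4,6-tris(benzyloxy)phenyl]-5,7-dimethoxy-4-(2-methylpropylidene)-3-(propan-2-yl)-3,4-dihydro-2H-chromene-6-carbaldehyde
Product: 24 (2R,3R,4S)-5,7-dimethoxy-4-(2-methylpropyl)-3-(propan-2-yl)-2-(2,4,6-trihydroxyphenyl)-3,4-dihydro-2H-chromene-6-carbaldehyde
Conditions: H2 (1 atm), 10% Pd/C, EtOAc/EtOH, rt
Reagents that add atoms: none
Why: Heterogeneous catalytic hydrogenation: syn addition of H2 to the exocyclic alkene and hydrogenolysis of the three benzyl ethers. With ring B and isopropyl equatorial, the 5-methoxy group pushes the alkylidene carbon to the pseudoaxial side, so hydrogen should reach C4 from the opposite face, anti to the isopropyl group; the isobutyl group then ends pseudoaxial and cis to isopropyl (4S).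

Step 15
Reactants: 24 (2R,3R,4S)-5,7-dimethoxy-4-(2-methylpropyl)-3-(propan-2-yl)-2-(2,4,6-trihydroxyphenyl)-3,4-dihydro-2H-chromene-6-carbaldehyde
Product: 26 (2R,3R,4S)-2-(3,5-diformyl-2,4,6-trihydroxyphenyl)-5,7-dimethoxy-4-(2-methylpropyl)-3-(propan-2-yl)-3,4-dihydro-2H-chromene-6-carbaldehyde, via bis(iminium) salt 25 (not isolated)
Conditions: POCl3, DMF, MeCN, 0 °C → rt; then H2O, 40 °C
Reagents that add atoms: N,N-dimethylformamide, CN(C)C=O; water, O
Why: Vilsmeier–Haack formylation of a free phloroglucinol ring: the chloroiminium ion substitutes both open positions of ring B to give 25, which water hydrolyses to the dialdehyde. Ring A, with a formyl group and only ether oxygens, is far less nucleophilic, so C8 should stay free, and the iminium groups stabilise O1–C2 against ionisation as soon as they are in place.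

Step 16
Reactants: 26 (2R,3R,4S)-2-(3,5-diformyl-2,4,6-trihydroxyphenyl)-5,7-dimethoxy-4-(2-methylpropyl)-3-(propan-2-yl)-3,4-dihydro-2H-chromene-6-carbaldehyde
Product: 27 (2R,3R,4S)-2-(3,5-diformyl-2,4,6-trihydroxyphenyl)-5,7-dihydroxy-4-(2-methylpropyl)-3-(propan-2-yl)-3,4-dihydro-2H-chromene-6-carbaldehyde
Conditions: BBr3 (excess), CH2Cl2, −78 → 0 °C; then H2O
Reagents that add atoms: none
Why: Lewis-acid cleavage of aryl methyl ethers: both methoxy groups flank the ring A formyl group, the first is cleaved with chelation assistance and the second by the excess reagent. The two formyl groups now on ring B disfavour ionisation of O1–C2 at low temperature, so the three stereocentres should be untouched.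

## Compound list

1 | 4-hydroxy-2,6-dimethoxybenzaldehyde | O=Cc1c(OC)cc(O)cc1OC | starting material
2 | 3-bromo-4-hydroxy-2,6-dimethoxybenzaldehyde | O=Cc1c(OC)c(Br)c(O)cc1OC | intermediate
3 | 3-bromo-2,6-dimethoxy-4-(methoxymethoxy)benzaldehyde | O=Cc1c(OC)c(Br)c(OCOC)cc1OC | intermediate
4 | 2-[3-bromo-2,6-dimethoxy-4-(methoxymethoxy)phenyl]-1,3-dioxolane | COc1cc(OCOC)c(Br)c(OC)c1C1OCCO1 | intermediate
5 | 3-methylbutan-2-one | CC(=O)C(C)C | starting material
6 | 1-[3-(1,3-dioxolan-2-yl)-2,4-dimethoxy-6-(methoxymethoxy)phenyl]-3-methylbutan-2-one | CC(C)C(=O)Cc1c(OC)c(C2OCCO2)c(OC)cc1OCOC | intermediate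
7 | 2-methylpropanal (isobutyraldehyde) | CC(C)C=O | starting material
8 | lithium alkoxide of 4-[3-(1,3-dioxolan-2-yl)-2,4-dimethoxy-6-(methoxymethoxy)phenyl]-5-hydroxy-2,6-dimethylheptan-3-one (diastereomer mixture) | CC(C)C([O-])C(C(=O)C(C)C)c1c(OC)c(C2OCCO2)c(OC)cc1OCOC.[Li+] | intermediate (not isolated)
9 | 4-[3-(1,3-dioxolan-2-yl)-2,4-dimethoxy-6-(methoxymethoxy)phenyl]-2,6-dimethyl-5-oxoheptan-3-yl methanesulfonate (diastereomer mixture) | CC(C)C(OS(C)(=O)=O)C(C(=O)C(C)C)c1c(OC)c(C2OCCO2)c(OC)cc1OCOC | intermediate (not isolated)
10 | (4E)-4-[3-(1,3-dioxolan-2-yl)-2,4-dimethoxy-6-(methoxymethoxy)phenyl]-2,6-dimethylhept-4-en-3-one | CC(C)C(=O)/C(=C/C(C)C)c1c(OC)c(C2OCCO2)c(OC)cc1OCOC | intermediate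
11 | (3S,4E)-4-[3-(1,3-dioxolan-2-yl)-2,4-dimethoxy-6-(methoxymethoxy)phenyl]-2,6-dimethylhept-4-en-3-ol | CC(C)[C@H](O)/C(=C/C(C)C)c1c(OC)c(C2OCCO2)c(OC)cc1OCOC | intermediate
12 | 2,4,6-trihydroxybenzaldehyde | O=Cc1c(O)cc(O)cc1O | starting material
13 | 2,4,6-tris(benzyloxy)benzaldehyde | O=Cc1c(OCc2ccccc2)cc(OCc2ccccc2)cc1OCc1ccccc1 | intermediate
14 | potassium salt of N-{1-[(4-methylphenyl)sulfonyl]-2-[2,4,6-tris(benzyloxy)phenyl]ethenyl}formamide | [K+].O=C[N-]C(=Cc1c(OCc2ccccc2)cc(OCc2ccccc2)cc1OCc1ccccc1)S(=O)(=O)c1ccc(C)cc1 | intermediate (not isolated)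
15 | 2-[2,4,6-tris(benzyloxy)phenyl]acetonitrile | N#CCc1c(OCc2ccccc2)cc(OCc2ccccc2)cc1OCc1ccccc1 | intermediate
16 | 2-[2,4,6-tris(benzyloxy)phenyl]acetic acid | OC(=O)Cc1c(OCc2ccccc2)cc(OCc2ccccc2)cc1OCc1ccccc1 | intermediate
17 | (3S,4E)-4-[3-(1,3-dioxolan-2-yl)-2,4-dimethoxy-6-(methoxymethoxy)phenyl]-2,6-dimethylhept-4-en-3-yl 2-[2,4,6-tris(benzyloxy)phenyl]acetate | CC(C)[C@H](OC(=O)Cc1c(OCc2ccccc2)cc(OCc2ccccc2)cc1OCc1ccccc1)/C(=C/C(C)C)c1c(OC)c(C2OCCO2)c(OC)cc1OCOC | intermediate
18 | trimethylsilyl ketene acetal of 17: [(1-{[(3S,4E)-4-[3-(1,3-dioxolan-2-yl)-2,4-dimethoxy-6-(methoxymethoxy)phenyl]-2,6-dimethylhept-4-en-3-yl]oxy}-2-[2,4,6-tris(benzyloxy)phenyl]ethenyl)oxy]trimethylsilane (ketene acetal geometry open) | CC(C)[C@H](OC(O[Si](C)(C)C)=Cc1c(OCc2ccccc2)cc(OCc2ccccc2)cc1OCc1ccccc1)/C(=C/C(C)C)c1c(OC)c(C2OCCO2)c(OC)cc1OCOC | intermediate (not isolated)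
19 | trimethylsilyl (3S,4Z)-4-[3-(1,3-dioxolan-2-yl)-2,4-dimethoxy-6-(methoxymethoxy)phenyl]-6-methyl-3-(propan-2-yl)-2-[2,4,6-tris(benzyloxy)phenyl]hept-4-enoate (either C2 epimer) | C[Si](C)(C)OC(=O)C(c1c(OCc2ccccc2)cc(OCc2ccccc2)cc1OCc1ccccc1)[C@@H](/C(=C/C(C)C)c1c(OC)c(C2OCCO2)c(OC)cc1OCOC)C(C)C | intermediate (not isolated)
20 | (3S,4Z)-4-[3-(1,3-dioxolan-2-yl)-2,4-dimethoxy-6-(methoxymethoxy)phenyl]-6-methyl-3-(propan-2-yl)-2-[2,4,6-tris(benzyloxy)phenyl]hept-4-enoic acid (either C2 epimer) | OC(=O)C(c1c(OCc2ccccc2)cc(OCc2ccccc2)cc1OCc1ccccc1)[C@@H](/C(=C/C(C)C)c1c(OC)c(C2OCCO2)c(OC)cc1OCOC)C(C)C | intermediate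
21 | (3S,4Z)-4-(3-formyl-6-hydroxy-2,4-dimethoxyphenyl)-6-methyl-3-(propan-2-yl)-2-[2,4,6-tris(benzyloxy)phenyl]hept-4-enoic acid (either C2 epimer) | OC(=O)C(c1c(OCc2ccccc2)cc(OCc2ccccc2)cc1OCc1ccccc1)[C@@H](/C(=C/C(C)C)c1c(O)cc(OC)c(C=O)c1OC)C(C)C | intermediate (precursor of the key step)
22 | C2 benzylic cation formed from 21 by loss of two electrons and CO2 (C3 and alkene unchanged) | [CH+](c1c(OCc2ccccc2)cc(OCc2ccccc2)cc1OCc1ccccc1)[C@@H](/C(=C/C(C)C)c1c(O)cc(OC)c(C=O)c1OC)C(C)C | intermediate (not isolated)
23 | (2R,3R,4Z)-2-[2,4,6-tris(benzyloxy)phenyl]-5,7-dimethoxy-4-(2-methylpropylidene)-3-(propan-2-yl)-3,4-dihydro-2H-chromene-6-carbaldehyde | CC(C)/C=C1\c2c(cc(OC)c(C=O)c2OC)O[C@@H](c2c(OCc3ccccc3)cc(OCc3ccccc3)cc2OCc2ccccc2)[C@@H]1C(C)C | intermediate (product of the key step)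
24 | (2R,3R,4S)-5,7-dimethoxy-4-(2-methylpropyl)-3-(propan-2-yl)-2-(2,4,6-trihydroxyphenyl)-3,4-dihydro-2H-chromene-6-carbaldehyde | CC(C)C[C@@H]1c2c(cc(OC)c(C=O)c2OC)O[C@@H](c2c(O)cc(O)cc2O)[C@@H]1C(C)C | intermediate
25 | bis(N,N-dimethyliminium) dichloride of 26 (both ring B formyl groups as CH=N+(CH3)2) | CC(C)C[C@@H]1c2c(cc(OC)c(C=O)c2OC)O[C@@H](c2c(O)c(C=[N+](C)C)c(O)c(C=[N+](C)C)c2O)[C@@H]1C(C)C.[Cl-].[Cl-] | intermediate (not isolated)
26 | (2R,3R,4S)-2-(3,5-diformyl-2,4,6-trihydroxyphenyl)-5,7-dimethoxy-4-(2-methylpropyl)-3-(propan-2-yl)-3,4-dihydro-2H-chromene-6-carbaldehyde | CC(C)C[C@@H]1c2c(cc(OC)c(C=O)c2OC)O[C@@H](c2c(O)c(C=O)c(O)c(C=O)c2O)[C@@H]1C(C)C | intermediate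
27 | (2R,3R,4S)-2-(3,5-diformyl-2,4,6-trihydroxyphenyl)-5,7-dihydroxy-4-(2-methylpropyl)-3-(propan-2-yl)-3,4-dihydro-2H-chromene-6-carbaldehyde | CC(C)C[C@@H]1c2c(cc(O)c(C=O)c2O)O[C@@H](c2c(O)c(C=O)c(O)c(C=O)c2O)[C@@H]1C(C)C | target

## Step count and weak points

Total: 16 steps. Longest linear sequence: 13 steps (from 1 through steps 1–6 and 10–16); the ring B branch (steps 7–9) joins at step 10.

**Step 13 (key step, proposed new method).**
- What may go wrong: oxidation of the phenol or of product 23 instead of the carboxylate; loss of the C3 proton from cation 22 (elimination into C2–C3, which destroys C3); slow closure, because ring closure forces the (Z)-isobutylidene group against the 5-methoxy group, leaving the cation time to oligomerise.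
- Fallback (known chemistry, separates decarboxylation from ring closure): it sets out from 20. Kochi-type oxidative decarboxylation with Pb(OAc)4 and pyridine in benzene at 70 °C should give the benzylic acetate, (2R,3Z)-3-[3-(1,3-dioxolan-2-yl)-2,4-dimethoxy-6-(methoxymethoxy)phenyl]-5-methyl-2-(propan-2-yl)-1-[2,4,6-tris(benzyloxy)phenyl]hex-3-en-1-yl acetate F1. Exposure of F1 to the conditions of step 12 (PPTS, wet t-BuOH, 70 °C) frees phenol and aldehyde and, under the same mild acid, ionises the benzylic acetate so that the phenol closes by SN1 etherification. The route is rejoined at 23.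

**Step 14.**
- What may go wrong: poor facial selectivity at C4; migration of the exocyclic double bond into the ring on palladium, with loss of the C3 centre; hydrogenolysis of O1–C2; reduction of the aldehyde.
- Fallback: from 23, a hydrogen-atom-transfer hydrogenation (Mn(dpm)3, PhSiH3, t-BuOOH, i-PrOH, rt) reduces the alkene through the C4 benzylic radical, which cannot isomerise the double bond and should take its hydrogen so that the isobutyl group ends pseudoaxial. This gives the saturated benzyl ether, (2R,3R,4S)-2-[2,4,6-tris(benzyloxy)phenyl]-5,7-dimethoxy-4-(2-methylpropyl)-3-(propan-2-yl)-3,4-dihydro-2H-chromene-6-carbaldehyde F2. Hydrogenolysis of F2 (H2, Pd(OH)2/C, EtOAc) then rejoins the route at 24.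

**Step 5.**
- What may go wrong: retro-aldol cleavage of the hindered aldolate during mesylation; formation of both alkene geometries; deconjugation under base.
- Fallback (a geometry-defined cross-coupling that also bypasses the hindered α-arylation of step 4): it sets out from 4, 5 and 7.
  - Base-mediated aldol condensation of 5 with 7 (only the methyl side can dehydrate) gives (4E)-2,6-dimethylhept-4-en-3-one F3.
  - Bromine addition and elimination with Et3N gives (4Z)-4-bromo-2,6-dimethylhept-4-en-3-one F4.
  - Bromine–lithium exchange on 4 (n-BuLi, THF, −78 °C) and quench with 2-isopropoxy-4,4,5,5-tetramethyl-1,3,2-dioxaborolane gives the boronate, 2-[3-(1,3-dioxolan-2-yl)-2,4-dimethoxy-6-(methoxymethoxy)phenyl]-4,4,5,5-tetramethyl-1,3,2-dioxaborolane F5.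
  - Suzuki–Miyaura coupling of F4 with F5 (Pd(OAc)2, SPhos, K3PO4, toluene/H2O) proceeds with retention of alkene geometry and rejoins the route at 10.

**Step 6.**
- What may go wrong: insufficient or reversed enantioselection, because the small group is a branched isopropyl; this would pass directly into the enantiomeric purity of C3.
- Fallback (resolution in place of asymmetric catalysis): from 10, Luche reduction (NaBH4, CeCl3·7H2O, MeOH) gives the racemic alcohol, rac-(4E)-4-[3-(1,3-dioxolan-2-yl)-2,4-dimethoxy-6-(methoxymethoxy)phenyl]-2,6-dimethylhept-4-en-3-ol F6. Esterification with (S)-O-methylmandelic acid (DCC, DMAP) and chromatographic separation gives the ester of the wanted alcohol, (3S,4E)-4-[3-(1,3-dioxolan-2-yl)-2,4-dimethoxy-6-(methoxymethoxy)phenyl]-2,6-dimethylhept-4-en-3-yl (2S)-2-methoxy-2-phenylacetate F7. Saponification (LiOH, THF/MeOH/H2O) rejoins the route at 11.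

**Step 16.**
- What may go wrong: Lewis-acid ionisation of O1–C2 with epimerisation, elimination, or re-closure through O5 once that oxygen is free (which in effect moves the formyl group from C6 to C8); incomplete cleavage of the second, non-chelated ether.
- Fallback (dealkylation of opposite polarity): from 26, nucleophilic demethylation with NaSEt in DMF at 100 °C attacks the methyl carbons, which are activated by the ortho formyl group, under non-ionising basic conditions and leads directly to 27. It makes no new compound (entered as F0 below).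

## Further compounds

F1 | step 13 | (2R,3Z)-3-[3-(1,3-dioxolan-2-yl)-2,4-dimethoxy-6-(methoxymethoxy)phenyl]-5-methyl-2-(propan-2-yl)-1-[2,4,6-tris(benzyloxy)phenyl]hex-3-en-1-yl acetate (either C1 epimer) | CC(=O)OC(c1c(OCc2ccccc2)cc(OCc2ccccc2)cc1OCc1ccccc1)[C@@H](/C(=C/C(C)C)c1c(OC)c(C2OCCO2)c(OC)cc1OCOC)C(C)C
F2 | step 14 | (2R,3R,4S)-2-[2,4,6-tris(benzyloxy)phenyl]-5,7-dimethoxy-4-(2-methylpropyl)-3-(propan-2-yl)-3,4-dihydro-2H-chromene-6-carbaldehyde | CC(C)C[C@@H]1c2c(cc(OC)c(C=O)c2OC)O[C@@H](c2c(OCc3ccccc3)cc(OCc3ccccc3)cc2OCc2ccccc2)[C@@H]1C(C)C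
F3 | step 5 | (4E)-2,6-dimethylhept-4-en-3-one | CC(C)C(=O)/C=C/C(C)C
F4 | step 5 | (4Z)-4-bromo-2,6-dimethylhept-4-en-3-one | CC(C)C(=O)/C(Br)=C/C(C)C
F5 | step 5 | 2-[3-(1,3-dioxolan-2-yl)-2,4-dimethoxy-6-(methoxymethoxy)phenyl]-4,4,5,5-tetramethyl-1,3,2-dioxaborolane | COc1cc(OCOC)c(B2OC(C)(C)C(C)(C)O2)c(OC)c1C1OCCO1
F6 | step 6 | rac-(4E)-4-[3-(1,3-dioxolan-2-yl)-2,4-dimethoxy-6-(methoxymethoxy)phenyl]-2,6-dimethylhept-4-en-3-ol | CC(C)C(O)/C(=C/C(C)C)c1c(OC)c(C2OCCO2)c(OC)cc1OCOC
F7 | step 6 | (3S,4E)-4-[3-(1,3-dioxolan-2-yl)-2,4-dimethoxy-6-(methoxymethoxy)phenyl]-2,6-dimethylhept-4-en-3-yl (2S)-2-methoxy-2-phenylacetate | CO[C@@H](c1ccccc1)C(=O)O[C@@H](C(C)C)/C(=C/C(C)C)c1c(OC)c(C2OCCO2)c(OC)cc1OCOC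
F0 | step 16 | none | none
A1 | alternative 1 | 4,4,5,5-tetramethyl-2-[(1Z)-4-methylpent-1-en-1-yl]-1,3,2-dioxaborolane | CC(C)C/C=C\B1OC(C)(C)C(C)(C)O1
A2 | alternative 1 | isopropyllithium (propan-2-yllithium) | [Li]C(C)C
A3 | alternative 1 | 2-{(3R,4S)-4-[3-(1,3-dioxolan-2-yl)-2,4-dimethoxy-6-(methoxymethoxy)phenyl]-2,6-dimethylheptan-3-yl}-4,4,5,5-tetramethyl-1,3,2-dioxaborolane | CC(C)C[C@H](c1c(OCOC)cc(OC)c(C2OCCO2)c1OC)[C@H](B1OC(C)(C)C(C)(C)O1)C(C)C
A4 | alternative 2 | 5-methyl-2-(propan-2-yl)-1-(2,4,6-trimethoxyphenyl)hexane-1,3-dione | COc1cc(OC)c(C(=O)C(C(C)C)C(=O)CC(C)C)c(OC)c1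
A5 | alternative 2 | 2-bromo-3,5-dimethoxyphenol | Oc1cc(OC)cc(OC)c1Br
A6 | alternative 2 | 8-bromo-5,7-dimethoxy-4-(2-methylpropyl)-3-(propan-2-yl)-2-(2,4,6-trimethoxyphenyl)chromenylium tetrafluoroborate | CC(C)Cc1c(C(C)C)c(-c2c(OC)cc(OC)cc2OC)[o+]c2c(Br)c(OC)cc(OC)c12.F[B-](F)(F)F
A7 | alternative 3 | 4-hydroxy-3-iodo-2,6-dimethoxybenzaldehyde | O=Cc1c(OC)c(I)c(O)cc1OC
A8 | alternative 3 | 2,6-dimethylhept-3-yne | CC(C)C#CCC(C)C
A9 | alternative 3 | carbon monoxide | [C-]#[O+]
A10 | alternative 3 | 5,7-dimethoxy-4-(2-methylpropyl)-2-oxo-3-(propan-2-yl)-2H-chromene-6-carbaldehyde | CC(C)Cc1c(C(C)C)c(=O)oc2cc(OC)c(C=O)c(OC)c12
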